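**Retrosynthetic overview**
- Last step: the target acid comes from its tert-butyl ester by acidolysis.
- Key disconnection: the depside C(aryl)–O bond, made from the ring A carboxylic acid (as O-nucleophile) and the C4–H bond of the ring B tert-butyl ester, through an aryl pinacolboronate formed and used in the same flask.
- Ring A acid: from 2,4-dimethoxy-6-methylbenzoic acid and N-methoxy-N-methylhexanamide by lateral dianion acylation.
- Ring B ester: from 2-methoxy-6-methylbenzoic acid and 1-bromobutane by lateral dianion alkylation, then tert-butyl ester formation.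
- No ring is formed: both benzene rings (ring A, ring B) are bought; order is ring A acid, ring B ester, C–O union, deprotection.

Assumption: the target has no stereocentre (it is achiral), so no stereocontrol is needed; the only stereocentre on the way is the racemic, transient one in adduct 4.

**Step 1**
Reactants: 1 2,4-dimethoxy-6-methylbenzoic acid; 2 N-methoxy-N-methylhexanamide
Product: 5 2,4-dimethoxy-6-(2-oxoheptyl)benzoic acid, via dilithio dianion 3 (not isolated), via tetrahedral lithium adduct 4 (not isolated)
Conditions: LiN(iPr)2 (2.3 equiv), THF, −78 → 0 °C, 1 h; then 2 (1.1 equiv), −78 → −20 °C; cold 1 M HCl to pH 3, bicarbonate/acid extraction, no heating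
Reagents that add atoms: none
Why: Lateral (benzylic) lithiation of an ortho-toluic acid as its carboxylate dianion, then Weinreb ketone synthesis, in which the chelated adduct 4 prevents over-addition and keeps the ketone masked from base until the cold acidic quench; no stereocentre remains.

**Step 2**
Reactants: 6 2-methoxy-6-methylbenzoic acid; 7 1-bromobutane
Product: 9 2-methoxy-6-pentylbenzoic acid, via dilithio dianion 8 (not isolated)
Conditions: LiN(iPr)2 (2.2 equiv), THF, −78 → 0 °C; then 7 (1.2 equiv), −78 °C → rt; 1 M HCl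
Reagents that add atoms: none
Why: Lateral lithiation of the toluic acid dianion and SN2 alkylation of the benzylic carbanion by a primary bromide (dianion alkylation of toluic acids), turning the methyl group into pentyl; no stereocentre.

**Step 3**
Reactants: 9 2-methoxy-6-pentylbenzoic acid
Product: 10 tert-butyl 2-methoxy-6-pentylbenzoate
Conditions: tert-butyl 2,2,2-trichloroacetimidate (2.0 equiv), BF3·OEt2 (5 mol%), CH2Cl2/cyclohexane (1:2), rt, 16 h
Reagents that add atoms: tert-butyl 2,2,2-trichloroacetimidate, CC(C)(C)OC(=N)C(Cl)(Cl)Cl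
Why: Imidate esterification transfers a tert-butyl cation to the carboxyl oxygen, so the di-ortho-substituted acyl carbon is never attacked and hindrance does not matter; no stereocentre.

**Step 4**
Reactants: 10 tert-butyl 2-methoxy-6-pentylbenzoate; 5 2,4-dimethoxy-6-(2-oxoheptyl)benzoic acid
Product: 12 tert-butyl 4-{[2,4-dimethoxy-6-(2-oxoheptyl)benzoyl]oxy}-2-methoxy-6-pentylbenzoate, via aryl pinacolboronate 11 (not isolated)
Conditions: (a) 10 (1.3 equiv), pinacolborane (2.0 equiv), [Ir(OMe)(cod)]2 (1.5 mol%), 4,4'-di-tert-butyl-2,2'-bipyridine (3 mol%), THF, 80 °C, 16 h, then volatiles removed in vacuo; (b) 5 (1.0 equiv), Cu(OTf)2 (20 mol%), 2,6-lutidine (1.0 equiv), MeCN, O2 (1 atm), 40 °C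
Reagents that add atoms: none
Why: Proposed new method: a one-flask, sterically controlled C–H acyloxylation, in which trivalent-iridium tris(boryl) catalysis borylates the only C–H of 10 without an ortho neighbour (C4) and the crude boronate 11 is coupled with the carboxylate of 5 by Cu(OTf)2 under O2. Carboxylate-bridged boron-to-copper transmetalation gives an aryl–divalent-copper carboxylate, a second divalent copper oxidises it to the aryl–trivalent-copper carboxylate, C–O reductive elimination releases the aryl ester, and O2 returns monovalent copper to the divalent state. The acid reacts only through its oxygen, so its hindered carbonyl is never activated and enol-lactonisation to the isocoumarin is avoided. The closest known reactions are the Chan–Lam O-arylation of carboxylic acids with arylboronic acids and one-pot C–H borylation/Chan–Lam etherification; no stereocentre is formed.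

**Step 5**
Reactants: 12 tert-butyl 4-{[2,4-dimethoxy-6-(2-oxoheptyl)benzoyl]oxy}-2-methoxy-6-pentylbenzoate
Product: 13 4-{[2,4-dimethoxy-6-(2-oxoheptyl)benzoyl]oxy}-2-methoxy-6-pentylbenzoic acid (CNP0169128.0)
Conditions: CF3CO2H/CH2Cl2 (1:4), 0 °C → rt, 2 h; co-evaporation with toluene below 25 °C
Reagents that add atoms: none
Why: Acidolysis of the tert-butyl ester by alkyl–oxygen cleavage (loss of the tert-butyl cation as isobutene) leaves the hindered aryl ester, the ketone and the methyl ethers untouched; no stereocentre.

**Compound list**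
1 | 2,4-dimethoxy-6-methylbenzoic acid | Cc1cc(OC)cc(OC)c1C(=O)O | starting material
2 | N-methoxy-N-methylhexanamide | CCCCCC(=O)N(C)OC | starting material
3 | lithium 2-(lithiomethyl)-4,6-dimethoxybenzoate (dilithio dianion of 1, not isolated) | [Li]Cc1cc(OC)cc(OC)c1C(=O)O[Li] | intermediate
4 | lithium 2-[2-(lithiooxy)-2-[methoxy(methyl)amino]heptyl]-4,6-dimethoxybenzoate (racemic tetrahedral adduct, not isolated) | CCCCCC(O[Li])(Cc1cc(OC)cc(OC)c1C(=O)O[Li])N(C)OC | intermediate
5 | 2,4-dimethoxy-6-(2-oxoheptyl)benzoic acid | CCCCCC(=O)Cc1cc(OC)cc(OC)c1C(=O)O | intermediate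
6 | 2-methoxy-6-methylbenzoic acid | Cc1cccc(OC)c1C(=O)O | starting material
7 | 1-bromobutane | CCCCBr | starting material
8 | lithium 2-(lithiomethyl)-6-methoxybenzoate (dilithio dianion of 6, not isolated) | [Li]Cc1cccc(OC)c1C(=O)O[Li] | intermediate
9 | 2-methoxy-6-pentylbenzoic acid | CCCCCc1cccc(OC)c1C(=O)O | intermediate
10 | tert-butyl 2-methoxy-6-pentylbenzoate | CCCCCc1cccc(OC)c1C(=O)OC(C)(C)C | intermediate
11 | tert-butyl 2-methoxy-6-pentyl-4-(4,4,5,5-tetramethyl-1,3,2-dioxaborolan-2-yl)benzoate (not isolated) | CCCCCc1cc(B2OC(C)(C)C(C)(C)O2)cc(OC)c1C(=O)OC(C)(C)C | intermediate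
12 | tert-butyl 4-{[2,4-dimethoxy-6-(2-oxoheptyl)benzoyl]oxy}-2-methoxy-6-pentylbenzoate | CCCCCC(=O)Cc1cc(OC)cc(OC)c1C(=O)Oc1cc(CCCCC)c(C(=O)OC(C)(C)C)c(OC)c1 | intermediate
13 | 4-{[2,4-dimethoxy-6-(2-oxoheptyl)benzoyl]oxy}-2-methoxy-6-pentylbenzoic acid | CCCCCC(=O)Cc1cc(OC)cc(OC)c1C(=O)Oc1cc(CCCCC)c(C(=O)O)c(OC)c1 | target

**Totals and risks**
Total step count: 5. Longest linear sequence: 4 steps (6 → 9 → 10 → 12 → 13); the ring A acid 5 is made in one step and joins at step 4.

The three steps most likely to fail:

Step 4 (the proposed new step). Transmetalation of the pinacol ester may be slow, so protodeboronation or phenol formation could win. Copper and O2 may oxidise the ArCH2C(=O) methylene. Base may convert 12 into the isocoumarin with loss of the ring B phenol. The fallback uses known chemistry and sets out from 11: it is oxidised with NaBO3·4H2O in THF/H2O at rt to tert-butyl 4-hydroxy-2-methoxy-6-pentylbenzoate F1. F1 is then acylated with acid 5 by Steglich esterification (DCC, catalytic DMAP, CH2Cl2, 0 °C), which forms the acyl C–O bond and returns to the route at 12.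

Step 1. The dianion may form incompletely, the amide may be enolised, and 5 may dehydrate to the enol lactone on work-up. The fallback sets out from 1 and goes through the isolable isocoumarin. CH3I and K2CO3 in DMF give methyl 2,4-dimethoxy-6-methylbenzoate F2. LiN(iPr)2 in THF at −78 °C followed by 2 gives methyl 2,4-dimethoxy-6-(2-oxoheptyl)benzoate F3. NaH in THF closes it to 6,8-dimethoxy-3-pentyl-1H-isochromen-1-one F4, which can be crystallised. KOH in aqueous EtOH at reflux followed by cold acidification opens the lactone and returns to the route at 5.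

Step 5. Acid may trigger enol-lactonisation with loss of the ring B phenol, tert-butylation of ring A, or decarboxylation. The fallback replaces acidolysis at the depside stage by neutral hydrogenolysis and sets out from 11, oxidised as above to F1. CF3CO2H/CH2Cl2 removes the tert-butyl group before the depside exists, giving 4-hydroxy-2-methoxy-6-pentylbenzoic acid F5. Benzyl bromide and KHCO3 in DMF give benzyl 4-hydroxy-2-methoxy-6-pentylbenzoate F6. DCC and catalytic DMAP with acid 5 give benzyl 4-{[2,4-dimethoxy-6-(2-oxoheptyl)benzoyl]oxy}-2-methoxy-6-pentylbenzoate F7. H2 (1 atm) over Pd/C (10 wt% palladium on carbon) in EtOAc returns to the route at 13.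

**Further compounds**
F1 | step 4 | tert-butyl 4-hydroxy-2-methoxy-6-pentylbenzoate | CCCCCc1cc(O)cc(OC)c1C(=O)OC(C)(C)C
F2 | step 1 | methyl 2,4-dimethoxy-6-methylbenzoate | Cc1cc(OC)cc(OC)c1C(=O)OC
F3 | step 1 | methyl 2,4-dimethoxy-6-(2-oxoheptyl)benzoate | CCCCCC(=O)Cc1cc(OC)cc(OC)c1C(=O)OC
F4 | step 1 | 6,8-dimethoxy-3-pentyl-1H-isochromen-1-one | CCCCCC1=Cc2cc(OC)cc(OC)c2C(=O)O1
F5 | step 5 | 4-hydroxy-2-methoxy-6-pentylbenzoic acid | CCCCCc1cc(O)cc(OC)c1C(=O)O
F6 | step 5 | benzyl 4-hydroxy-2-methoxy-6-pentylbenzoate | CCCCCc1cc(O)cc(OC)c1C(=O)OCc1ccccc1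
F7 | step 5 | benzyl 4-{[2,4-dimethoxy-6-(2-oxoheptyl)benzoyl]oxy}-2-methoxy-6-pentylbenzoate | CCCCCC(=O)Cc1cc(OC)cc(OC)c1C(=O)Oc1cc(CCCCC)c(C(=O)OCc2ccccc2)c(OC)c1
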